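**Strategy.** Ring C is disconnected across C2–C3 and C4–C4a. The precursor is an O-aryl O-acetyl acetal in which the future O1–C2 bond already links a benzyl-protected resorcinol (ring A) to the silylated 2,4-dihydroxybenzaldehyde carbon (ring B). Ionization gives an aryl oxocarbenium ion, a cationic 2-oxadiene made of O1=C2 and the C8a=C4a edge of ring A. A chiral counteranion catalyst lets ethoxyacetylene, a ketene equivalent, add to C2, and the ketenium ion then closes onto C4a, which is ortho to O1 and para to O7. One operation thus builds the chromanone ring and sets C2. Late diiodination ortho to the freed 7-OH and twofold Stille prenylation finish ring A.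

Key step: step 3

Remark: the sense of induction of the chiral acid in step 3 cannot be assigned in advance. The enantiomer of the acid that gives (2S)-8 is chosen by a test run.

**Step 1**
Reactants: 1 2,4-dihydroxybenzaldehyde
Product: 2 2,4-bis(triisopropylsilyloxy)benzaldehyde
Conditions: i-Pr3SiCl (2.5 equiv), imidazole (5 equiv), DMAP (cat.), DMF, 40 °C
Reagents that add atoms: triisopropylsilyl chloride, CC(C)[Si](Cl)(C(C)C)C(C)C
Why: Imidazole-promoted silyl ether formation on both phenols; the bulky TIPS ethers should survive phenoxide, acid and palladium later and are poor neighbouring groups.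

**Step 2**
Reactants: 2 2,4-bis(triisopropylsilyloxy)benzaldehyde; 3 3-(benzyloxy)phenol
Product: 5 [3-(benzyloxy)phenoxy][2,4-bis(triisopropylsilyloxy)phenyl]methyl acetate, via bromo acetate 4 (not isolated)
Conditions: AcBr (1.05 equiv), CH2Cl2, 0 °C; then added to 3, Cs2CO3, MeCN, −20 °C → rt
Reagents that add atoms: acetyl bromide, CC(Br)=O
Why: Acetyl bromide adds across the aldehyde C=O (α-haloalkyl ester formation) and the caesium phenoxide displaces bromide at oxygen (Williamson-type O-alkylation), giving a mixed acetal in which only acetate can leave; the acetal centre is racemic and is erased in step 3.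

**Step 3**
Reactants: 5 [3-(benzyloxy)phenoxy][2,4-bis(triisopropylsilyloxy)phenyl]methyl acetate; 6 ethoxyacetylene
Product: 8 (2S)-7-(benzyloxy)-2-[2,4-bis(triisopropylsilyloxy)phenyl]chroman-4-one, via 4-ethoxy-2H-chromene 7 (not isolated)
Conditions: IDPi acid HN[P(=NSO2CF3)(L)]2, L = 3,3'-bis[3,5-(CF3)2C6H3]-1,1'-binaphthyl-2,2'-diolate (5 mol %; the antipode that gives the 2S ketone), 6 (5 equiv, slow addition), 5 Å MS, toluene (0.02 M), −60 °C; then 1 M aq. HCl, THF, 0 °C
Reagents that add atoms: water, O
Why: Proposed new method: the IDPi acid ionizes the acetate of 5 to an aryl oxocarbenium ion held as a contact ion pair with the confined chiral anion; the CH terminus of ethoxyacetylene adds to C2 (C2–C3 bond) and the resulting O-ethyl ketenium ion is trapped at once by the ring A carbon ortho to O1 and para to the benzyloxy group (C4–C4a bond), proton loss regenerating the acid. The closest known reaction type is the Lewis acid promoted oxa-Povarov reaction of aryl oxocarbenium ions with alkenes and alkynes (Prins-type addition, then Friedel–Crafts closure), here made catalytic and enantioselective by asymmetric counteranion-directed Brønsted acid catalysis and run with an ynol ether as ketene equivalent. The pyran ring closes in a 6-exo-dig Friedel–Crafts mode on the sp carbon of the ketenium ion, the C3=C4 bond ending inside the ring. The C2 stereocenter is set in the C2–C3 bond-forming addition, the chiral IDPi anion shielding one face of the planar oxocarbenium ion so that 2S results. The step needs closure para to the benzyl ether and not between the two oxygens, and no capture of the ketenium ion by the 2'-silyloxy oxygen; the lower hindrance and double activation of the para carbon and the bulky, weakly basic OTIPS group should secure both. Dilute aqueous HCl in the work-up hydrolyses enol ether 7 to ketone 8 without touching C2.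

**Step 4**
Reactants: 8 (2S)-7-(benzyloxy)-2-[2,4-bis(triisopropylsilyloxy)phenyl]chroman-4-one
Product: 9 (2S)-2-[2,4-bis(triisopropylsilyloxy)phenyl]-7-hydroxychroman-4-one
Conditions: H2 (1 atm), Pd/C (10 wt % Pd), EtOAc, rt
Reagents that add atoms: none
Why: Hydrogenolysis of the benzyl ether frees the 7-OH under neutral conditions that should leave the aryl silyl ethers, the ketone and C2 alone.

**Step 5**
Reactants: 9 (2S)-2-[2,4-bis(triisopropylsilyloxy)phenyl]-7-hydroxychroman-4-one
Product: 10 (2S)-2-[2,4-bis(triisopropylsilyloxy)phenyl]-7-hydroxy-6,8-diiodochroman-4-one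
Conditions: N-iodosuccinimide (2.2 equiv), DMF, 0 °C → rt, dark
Reagents that add atoms: N-iodosuccinimide, O=C1CCC(=O)N1I
Why: Electrophilic aromatic iodination: the free 7-OH together with O1 activates only C6 and C8 (its para position C4a is substituted), while the bulky OTIPS groups shield ring B.

**Step 6**
Reactants: 10 (2S)-2-[2,4-bis(triisopropylsilyloxy)phenyl]-7-hydroxy-6,8-diiodochroman-4-one; 11 tributyl(3-methylbut-2-en-1-yl)stannane
Product: 12 (2S)-2-[2,4-bis(triisopropylsilyloxy)phenyl]-7-hydroxy-6,8-bis(3-methylbut-2-en-1-yl)chroman-4-one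
Conditions: 11 (3 equiv), Pd(PPh3)4 (10 mol %), DMF, 90 °C
Reagents that add atoms: none
Why: Twofold Stille coupling under neutral conditions, the allyl unit being delivered at its tin-bearing CH2 terminus so that linear prenyl groups should result, with no base present that could open the chromanone and racemize C2.

**Step 7**
Reactants: 12 (2S)-2-[2,4-bis(triisopropylsilyloxy)phenyl]-7-hydroxy-6,8-bis(3-methylbut-2-en-1-yl)chroman-4-one
Product: 13 (2S)-2-(2,4-dihydroxyphenyl)-7-hydroxy-6,8-bis(3-methylbut-2-en-1-yl)chroman-4-one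
Conditions: Bu4NF (2.5 equiv), AcOH (2.5 equiv), THF, 0 °C
Reagents that add atoms: none
Why: Fluoride-mediated cleavage of both aryl silyl ethers, buffered with acetic acid to avoid phenoxide-driven retro-oxa-Michael opening (racemization of C2) and acid-driven cyclization of the prenyl groups.

**Compound list**
1 | 2,4-dihydroxybenzaldehyde | O=Cc1ccc(O)cc1O | starting material
2 | 2,4-bis(triisopropylsilyloxy)benzaldehyde | O=Cc1ccc(O[Si](C(C)C)(C(C)C)C(C)C)cc1O[Si](C(C)C)(C(C)C)C(C)C | intermediate
3 | 3-(benzyloxy)phenol | Oc1cccc(OCc2ccccc2)c1 | starting material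
4 | bromo[2,4-bis(triisopropylsilyloxy)phenyl]methyl acetate (racemic) | CC(=O)OC(Br)c1ccc(O[Si](C(C)C)(C(C)C)C(C)C)cc1O[Si](C(C)C)(C(C)C)C(C)C | intermediate
5 | [3-(benzyloxy)phenoxy][2,4-bis(triisopropylsilyloxy)phenyl]methyl acetate (racemic) | CC(=O)OC(Oc1cccc(OCc2ccccc2)c1)c1ccc(O[Si](C(C)C)(C(C)C)C(C)C)cc1O[Si](C(C)C)(C(C)C)C(C)C | intermediate
6 | ethoxyacetylene (ethoxyethyne) | CCOC#C | starting material
7 | (2S)-7-(benzyloxy)-2-[2,4-bis(triisopropylsilyloxy)phenyl]-4-ethoxy-2H-chromene | c1ccccc1COc1ccc2c(c1)O[C@H](c1ccc(O[Si](C(C)C)(C(C)C)C(C)C)cc1O[Si](C(C)C)(C(C)C)C(C)C)C=C2OCC | intermediate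
8 | (2S)-7-(benzyloxy)-2-[2,4-bis(triisopropylsilyloxy)phenyl]chroman-4-one | c1ccccc1COc1ccc2c(c1)O[C@H](c1ccc(O[Si](C(C)C)(C(C)C)C(C)C)cc1O[Si](C(C)C)(C(C)C)C(C)C)CC2=O | intermediate
9 | (2S)-2-[2,4-bis(triisopropylsilyloxy)phenyl]-7-hydroxychroman-4-one | Oc1ccc2c(c1)O[C@H](c1ccc(O[Si](C(C)C)(C(C)C)C(C)C)cc1O[Si](C(C)C)(C(C)C)C(C)C)CC2=O | intermediate
10 | (2S)-2-[2,4-bis(triisopropylsilyloxy)phenyl]-7-hydroxy-6,8-diiodochroman-4-one | Oc1c(I)cc2c(c1I)O[C@H](c1ccc(O[Si](C(C)C)(C(C)C)C(C)C)cc1O[Si](C(C)C)(C(C)C)C(C)C)CC2=O | intermediate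
11 | tributyl(3-methylbut-2-en-1-yl)stannane | CCCC[Sn](CCCC)(CCCC)CC=C(C)C | starting material
12 | (2S)-2-[2,4-bis(triisopropylsilyloxy)phenyl]-7-hydroxy-6,8-bis(3-methylbut-2-en-1-yl)chroman-4-one | CC(C)=CCc1cc2c(c(CC=C(C)C)c1O)O[C@H](c1ccc(O[Si](C(C)C)(C(C)C)C(C)C)cc1O[Si](C(C)C)(C(C)C)C(C)C)CC2=O | intermediate
13 | (2S)-2-(2,4-dihydroxyphenyl)-7-hydroxy-6,8-bis(3-methylbut-2-en-1-yl)chroman-4-one | CC(C)=CCc1cc2c(c(CC=C(C)C)c1O)O[C@H](c1ccc(O)cc1O)CC2=O | target

**Total step count:** 7. **Longest linear sequence:** 7 steps (1 → 13); compounds 3, 6 and 11 are purchased.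

**Steps most likely to fail**

Step 3 (proposed new method). The strong acid may consume the ynol ether by protonation and oligomerization faster than it ionizes 5. The ketenium ion may be intercepted by acetate before ring closure. The oxocarbenium ion may alkylate ring A of a second molecule. The ion pair may give poor facial selectivity. Fallback with known chemistry, making the two bonds one after the other and securing the enantiomer by resolution: from 5, Me3SiOTf-promoted Mukaiyama-type addition of 1,1-bis(trimethylsilyloxy)ethene (CH2Cl2, −78 °C) and aqueous work-up would give racemic 3-[3-(benzyloxy)phenoxy]-3-[2,4-bis(triisopropylsilyloxy)phenyl]propanoic acid F1. Intramolecular Friedel–Crafts acylation through the mixed trifluoroacetic anhydride (TFAA, CH2Cl2, 0 °C) would close ring C to racemic 7-(benzyloxy)-2-[2,4-bis(triisopropylsilyloxy)phenyl]chroman-4-one F2. Kinetic resolution by asymmetric transfer hydrogenation (RuCl[(R,R)-TsDPEN](p-cymene), HCO2H/Et3N, EtOAc, rt, stopped near half conversion) should reduce the 2R enantiomer to the cis alcohol (2R,4R)-7-(benzyloxy)-2-[2,4-bis(triisopropylsilyloxy)phenyl]chroman-4-ol F3, which is separated by chromatography, and leave 8, where the route is rejoined.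

Step 6. The prenyl group may be transferred with allylic transposition (reverse prenyl). The second coupling at the hindered C8 position may stall. Protodeiodination may compete next to the free phenol. Fallback: from 10, twofold Stille coupling with allyltributylstannane (Pd(PPh3)4, DMF, 90 °C), which has no regiochemical ambiguity, would give (2S)-6,8-diallyl-2-[2,4-bis(triisopropylsilyloxy)phenyl]-7-hydroxychroman-4-one F4. Twofold olefin cross-metathesis with 2-methyl-2-butene (second-generation Grubbs catalyst, CH2Cl2, 40 °C) would turn both allyl groups into prenyl groups and return to 12.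

Step 2. The bromo acetate may revert to aldehyde and acetyl bromide, which then acetylates the phenoxide. It may also ionize and alkylate the electron-rich phenol at carbon instead of oxygen. Fallback: from 2, Pinnick oxidation (NaClO2, NaH2PO4, 2-methyl-2-butene, t-BuOH/H2O) would give 2,4-bis(triisopropylsilyloxy)benzoic acid F5. Steglich esterification with 3 (DCC, DMAP, CH2Cl2) would give 3-(benzyloxy)phenyl 2,4-bis(triisopropylsilyloxy)benzoate F6. Reductive acetylation (i-Bu2AlH, CH2Cl2, −78 °C; then Ac2O, pyridine, DMAP) would trap the tetrahedral intermediate as the acetate and return to 5.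

**Further compounds**
F1 | step 3 | 3-[3-(benzyloxy)phenoxy]-3-[2,4-bis(triisopropylsilyloxy)phenyl]propanoic acid (racemic) | OC(=O)CC(Oc1cccc(OCc2ccccc2)c1)c1ccc(O[Si](C(C)C)(C(C)C)C(C)C)cc1O[Si](C(C)C)(C(C)C)C(C)C
F2 | step 3 | 7-(benzyloxy)-2-[2,4-bis(triisopropylsilyloxy)phenyl]chroman-4-one (racemic) | c1ccccc1COc1ccc2c(c1)OC(c1ccc(O[Si](C(C)C)(C(C)C)C(C)C)cc1O[Si](C(C)C)(C(C)C)C(C)C)CC2=O
F3 | step 3 | (2R,4R)-7-(benzyloxy)-2-[2,4-bis(triisopropylsilyloxy)phenyl]chroman-4-ol | c1ccccc1COc1ccc2c(c1)O[C@@H](c1ccc(O[Si](C(C)C)(C(C)C)C(C)C)cc1O[Si](C(C)C)(C(C)C)C(C)C)C[C@H]2O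
F4 | step 6 | (2S)-6,8-diallyl-2-[2,4-bis(triisopropylsilyloxy)phenyl]-7-hydroxychroman-4-one | C=CCc1cc2c(c(CC=C)c1O)O[C@H](c1ccc(O[Si](C(C)C)(C(C)C)C(C)C)cc1O[Si](C(C)C)(C(C)C)C(C)C)CC2=O
F5 | step 2 | 2,4-bis(triisopropylsilyloxy)benzoic acid | OC(=O)c1ccc(O[Si](C(C)C)(C(C)C)C(C)C)cc1O[Si](C(C)C)(C(C)C)C(C)C
F6 | step 2 | 3-(benzyloxy)phenyl 2,4-bis(triisopropylsilyloxy)benzoate | O=C(Oc1cccc(OCc2ccccc2)c1)c1ccc(O[Si](C(C)C)(C(C)C)C(C)C)cc1O[Si](C(C)C)(C(C)C)C(C)C
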